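**Retrosynthetic overview**

1. Target 27 ⇐ alkenyl boronate 26 (C–B oxidation unveils the 2-oxopropyl ketone last) ⇐ ring-A carbaldehyde 19 (boron-Wittig homologation of the formyl group; ketal, silyl ether and ester removed on the way, C6/C8 equilibrated).
2. 19 ⇐ siloxydiene 8 (ring B) + dienal 17 (the whole side chain): C8a–C1 bond by vinylogous Michael addition, then ring A closed at C2–C3 by aldol condensation (amine-catalysed formal [3+3] annulation).
3. Enabling feature: ring A (C1, C2, C3, C4, C4a, C8a) is a cyclohexa-1,3-diene (C2=C3–C4=C4a) with a methyl group on C3 and a carbon chain on C2, i.e. a latent 2-methylcyclohexa-1,3-diene-1-carbaldehyde. C3 is a former methyl-ketone carbon, C2 a former enal α-carbon, and the only sp3 atoms of ring A (C1, C8a) are the Michael acceptor and donor carbons.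
4. 8 ⇐ Birch reduction of a 4-substituted 2,6-dimethylanisole; 17 ⇐ Negishi carboalumination, Sharpless epoxidation and epoxy silyl ether 1,2-shift (quaternary carbon), HWE olefination, Heck reaction.
5. Ring order: ring B first (from the benzene ring, step 2), ring A last (step 12).

Key step: step 12

Remark: locants follow the hexahydronaphthalene numbering of the target (C1 bears the side chain, C2 the 2-oxopropyl group, C3 the methyl group, C7 is the ring-B carbonyl). C6 and C8 are α to that ketone and are assumed to equilibrate to the all-equatorial (6S,8R) arrangement of the target, so they are left uncontrolled until step 16.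

**Route**

Step 1
Reactants: 1 4-bromo-2,6-dimethylanisole; 2 (±)-propylene oxide
Product: 4 (±)-1-(4-methoxy-3,5-dimethylphenyl)propan-2-ol, via arylmagnesium bromide 3 (not isolated)
Conditions: Mg, THF, reflux; then CuI (10 mol%), 2, −30 → 0 °C; aq. NH4Cl
Reagents that add atoms: none
Why: CuI-catalysed ring opening of the epoxide by the aryl Grignard reagent at its unsubstituted carbon gives the secondary alcohol, whose carbinol centre is oxidised in step 4 so its configuration does not matter.

Step 2
Reactants: 4 (±)-1-(4-methoxy-3,5-dimethylphenyl)propan-2-ol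
Product: 5 1-(4-methoxy-3,5-dimethylcyclohexa-1,4-dien-1-yl)propan-2-ol (racemic diastereomer mixture)
Conditions: Li, NH3(l), THF, t-BuOH, −78 → −33 °C; NH4Cl
Reagents that add atoms: none
Why: Birch reduction keeps the methoxy-bearing carbon and the side-chain-bearing carbon on double bonds, so the dihydroanisole already holds the future C4a=C8a alkene and a C7 enol ether as latent ring-B ketone.

Step 3
Reactants: 5 1-(4-methoxy-3,5-dimethylcyclohexa-1,4-dien-1-yl)propan-2-ol
Product: 6 1-(6,10-dimethyl-1,4-dioxaspiro[4.5]dec-7-en-8-yl)propan-2-ol (stereoisomer mixture)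
Conditions: HOCH2CH2OH (5 equiv), TsOH·H2O (2 mol%), CH2Cl2, 0 °C
Reagents that add atoms: ethylene glycol, OCCO
Why: acid-catalysed transketalisation of the enol ether should trap the oxocarbenium ion as the dioxolane before the β,γ-alkene can move into conjugation; the two methyl-bearing carbons form unselectively and are corrected in step 16.

Step 4
Reactants: 6 1-(6,10-dimethyl-1,4-dioxaspiro[4.5]dec-7-en-8-yl)propan-2-ol
Product: 7 1-(6,10-dimethyl-1,4-dioxaspiro[4.5]dec-7-en-8-yl)propan-2-one
Conditions: Dess–Martin periodinane, NaHCO3, CH2Cl2, 0 °C → rt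
Reagents that add atoms: none
Why: buffered Dess–Martin oxidation should give the β,γ-unsaturated methyl ketone without touching the ketal or moving the ring alkene.

Step 5
Reactants: 7 1-(6,10-dimethyl-1,4-dioxaspiro[4.5]dec-7-en-8-yl)propan-2-one
Product: 8 tert-butyl{[(1Z)-1-(6,10-dimethyl-1,4-dioxaspiro[4.5]dec-7-en-8-yl)prop-1-en-2-yl]oxy}dimethylsilane (racemic, stereoisomer mixture at the methyl-bearing carbons)
Conditions: KN(SiMe3)2, THF, −78 °C; TBSCl; chromatography on Et3N-deactivated silica
Reagents that add atoms: tert-butyldimethylsilyl chloride, CC(C)(C)[Si](C)(C)Cl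
Why: enolate O-silylation after deprotonation at the doubly activated CH2 between the carbonyl group and the ring alkene gives the linear 1-silyloxydiene, and Z/E mixtures are usable because this carbon becomes sp2 C3.

Step 6
Reactants: 9 (2E)-3-methylpent-2-en-4-yn-1-ol
Product: 11 (2E,4E)-5-iodo-3,4-dimethylpenta-2,4-dien-1-ol, via alkenylalane 10 (not isolated)
Conditions: AlMe3 (3 equiv), Cp2ZrCl2 (0.3 equiv), CH2Cl2, −20 °C → rt; then I2, THF, −30 °C; aq. K2CO3
Reagents that add atoms: trimethylaluminium, C[Al](C)C; iodine, II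
Why: Negishi carboalumination adds Me–Al syn across the terminal alkyne with methyl on the internal carbon, and iodinolysis with retention gives the (E)-alkenyl iodide.

Step 7
Reactants: 11 (2E,4E)-5-iodo-3,4-dimethylpenta-2,4-dien-1-ol
Product: 12 [(2S,3S)-3-[(1E)-1-iodoprop-1-en-2-yl]-3-methyloxiran-2-yl]methanol
Conditions: Ti(OiPr)4 (10 mol%), L-(+)-diethyl tartrate (12 mol%), t-BuOOH, 4 Å MS, CH2Cl2, −20 °C
Reagents that add atoms: tert-butyl hydroperoxide, CC(C)(C)OO
Why: Katsuki–Sharpless asymmetric epoxidation of the allylic alcohol (the iodoalkene is not hydroxyl-directed) with L-(+)-tartrate should give the (2S,3S)-epoxide in the same facial sense as for geraniol.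

Step 8
Reactants: 12 [(2S,3S)-3-[(1E)-1-iodoprop-1-en-2-yl]-3-methyloxiran-2-yl]methanol
Product: 13 tert-butyl{[(2S,3S)-3-[(1E)-1-iodoprop-1-en-2-yl]-3-methyloxiran-2-yl]methoxy}dimethylsilane
Conditions: TBSCl, imidazole, DMF, 0 °C
Reagents that add atoms: tert-butyldimethylsilyl chloride, CC(C)(C)[Si](C)(C)Cl
Why: standard silylation of the primary alcohol provides the epoxy silyl ether needed for the 1,2-shift and leaves both stereocentres untouched.

Step 9
Reactants: 13 tert-butyl{[(2S,3S)-3-[(1E)-1-iodoprop-1-en-2-yl]-3-methyloxiran-2-yl]methoxy}dimethylsilane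
Product: 14 (2S,3E)-2-{[tert-butyl(dimethyl)silyl]oxymethyl}-4-iodo-2,3-dimethylbut-3-enal
Conditions: MeAl(OAr)2 (Ar = 4-bromo-2,6-di-tert-butylphenyl, 2 equiv, made in situ from AlMe3 and ArOH), CH2Cl2, −78 °C
Reagents that add atoms: none
Why: Maruoka–Yamamoto rearrangement, in which the bulky aluminium Lewis acid opens the epoxide at the tertiary allylic carbon and the siloxymethyl group shifts to it anti to the leaving oxygen (stereospecific 1,2-shift with inversion), turning the (2S,3S)-epoxide into the (S)-configured α-quaternary aldehyde.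

Step 10
Reactants: 14 (2S,3E)-2-{[tert-butyl(dimethyl)silyl]oxymethyl}-4-iodo-2,3-dimethylbut-3-enal
Product: 15 methyl (2E,4S,5E)-4-{[tert-butyl(dimethyl)silyl]oxymethyl}-6-iodo-4,5-dimethylhexa-2,5-dienoate
Conditions: (MeO)2P(O)CH2CO2Me, LiCl, DBU, MeCN, 0 °C → rt
Reagents that add atoms: trimethyl phosphonoacetate, COC(=O)CP(=O)(OC)OC
Why: Masamune–Roush Horner–Wadsworth–Emmons olefination of the non-enolisable α-quaternary aldehyde should give the (E)-enoate.

Step 11
Reactants: 15 methyl (2E,4S,5E)-4-{[tert-butyl(dimethyl)silyl]oxymethyl}-6-iodo-4,5-dimethylhexa-2,5-dienoate; 16 acrolein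
Product: 17 methyl (2E,4S,5E,7E)-4-{[tert-butyl(dimethyl)silyl]oxymethyl}-4,5-dimethyl-9-oxonona-2,5,7-trienoate
Conditions: Pd(OAc)2 (5 mol%), Bu4NCl, NaHCO3, DMF, 40 °C
Reagents that add atoms: none
Why: Heck reaction under Jeffery conditions (syn-carbopalladation of acrolein, syn-β-hydride elimination) should give the (2E,4E)-dienal with retention of the alkenyl iodide geometry, the enoate being unable to cyclise onto the alkenylpalladium.

Step 12
Reactants: 8 tert-butyl{[(1Z)-1-(6,10-dimethyl-1,4-dioxaspiro[4.5]dec-7-en-8-yl)prop-1-en-2-yl]oxy}dimethylsilane (racemic, 2.5 equiv); 17 methyl (2E,4S,5E,7E)-4-{[tert-butyl(dimethyl)silyl]oxymethyl}-4,5-dimethyl-9-oxonona-2,5,7-trienoate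
Product: 19 methyl (2E,4S,5E)-4-{[tert-butyl(dimethyl)silyl]oxymethyl}-6-[(1S,8aR)-7,7-(ethylenedioxy)-2-formyl-3,6,8-trimethyl-1,5,6,7,8,8a-hexahydronaphthalen-1-yl]-4,5-dimethylhexa-2,5-dienoate (C6/C8 epimer mixture), via β-silyloxy aldehyde cycloadduct 18 (not isolated)
Conditions: (S)-2-[diphenyl(trimethylsilyloxy)methyl]pyrrolidine (20 mol%), 4-nitrobenzoic acid (20 mol%), H2O (1 equiv), CH2Cl2, −20 °C → rt
Reagents that add atoms: none
Why: Proposed new method: the (S)-diarylprolinol silyl ether converts 17 into its E-iminium ion, the endocyclic γ-carbon of siloxydiene 8 (future C8a) adds to C-β (future C1) in a vinylogous Mukaiyama–Michael step, and the enamine carbon so formed (future C2) attacks the silyloxy-allyl cation/methyl-ketone carbon (future C3), closing ring A at the C2–C3 bond in a 6-(enolexo)-exo-trig aldol-type cyclisation to 18 (present as its enamine/iminium with the catalyst), after which enamine-assisted β-elimination of tert-butyldimethylsilanol makes C2=C3 and hydrolysis frees the catalyst. The closest known reaction types are the iminium-catalysed vinylogous Mukaiyama–Michael addition of silyl dienol ethers to enals, the amine-catalysed [3+3]/[4+2] condensation of two enals to cyclohexa-1,3-dienecarbaldehydes (safranal-type products) and the amine-salt cyclodehydration of 7-oxo-aldehydes, and what is new is their merger with a ketone-derived siloxydiene. C1 is set by the catalyst, whose diphenyl(silyloxy)methyl group blocks one face of the iminium ion so that addition to the open face should give (1S); C8a should follow from a compact endo-type arrangement (iminium chain over the diene, ring B away from the catalyst) that gives the trans C1-H/C8a-H relationship (8aR), and the enantiomer of racemic 8 that can react anti to its C8 methyl group should react faster, which is why 8 is used in excess. The step needs γ- over α-attack of the dienol ether (the γ-carbon is an unhindered ring =CH, the α-carbon is flanked by the ring and the silyloxy carbon), 1,4- over 1,6-addition to the dienal (C5 of 17 is fully substituted) and discrimination against the enoate (neopentyl β-carbon, no iminium activation). Ring closure needs the acetyl-derived carbon syn to C8a, which the allyl-cation character of the silyloxycarbenium intermediate (rotation about C4–C4a) should provide. C6 and C8 are not controlled here and are corrected in step 16.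

Step 13
Reactants: 20 bis[(pinacolato)boryl]methane
Product: 22 1,1-bis[(pinacolato)boryl]ethane, via lithiated diborylmethane 21 (not isolated)
Conditions: lithium 2,2,6,6-tetramethylpiperidide, THF, 0 °C; MeI, 0 °C → rt
Reagents that add atoms: iodomethane, CI
Why: deprotonation of the geminal bis(boronate) gives a boron-stabilised carbanion that is methylated by SN2 reaction with iodomethane.

Step 14
Reactants: 19 ring-A carbaldehyde (as in step 12); 22 1,1-bis[(pinacolato)boryl]ethane
Product: 24 methyl (2E,4S,5E)-4-{[tert-butyl(dimethyl)silyl]oxymethyl}-6-[(1S,8aR)-7,7-(ethylenedioxy)-3,6,8-trimethyl-2-[2-(4,4,5,5-tetramethyl-1,3,2-dioxaborolan-2-yl)prop-1-en-1-yl]-1,5,6,7,8,8a-hexahydronaphthalen-1-yl]-4,5-dimethylhexa-2,5-dienoate (alkene isomers, C6/C8 epimer mixture), via lithiated diborylethane 23 (not isolated)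
Conditions: 22, lithium 2,2,6,6-tetramethylpiperidide, THF, 0 °C; then 19, −78 °C → rt; aq. NH4Cl
Reagents that add atoms: none
Why: boron-Wittig reaction, in which the α-boryl carbanion adds to the aldehyde and syn-elimination of the O–B(pin) unit gives the alkenyl boronate (either alkene geometry serves), with ester, ketal and silyl ether expected to survive at −78 °C.

Step 15
Reactants: 24 alkenyl boronate (as in step 14)
Product: 25 methyl (2E,4S,5E)-4-(hydroxymethyl)-4,5-dimethyl-6-[(1S,8aR)-3,6,8-trimethyl-7-oxo-2-[2-(4,4,5,5-tetramethyl-1,3,2-dioxaborolan-2-yl)prop-1-en-1-yl]-1,5,6,7,8,8a-hexahydronaphthalen-1-yl]hexa-2,5-dienoate (C6/C8 epimer mixture)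
Conditions: 2 M aq. HCl/THF (1:5), 30 °C
Reagents that add atoms: water, O
Why: acid-catalysed hydrolysis should remove the strained dioxolane of the α,α'-dimethyl ketone and the primary silyl ether, while the alkenyl pinacol boronate and the methyl ester should survive dilute acid.

Step 16
Reactants: 25 keto alcohol boronate (as in step 15)
Product: 26 (2E,4S,5E)-4-(hydroxymethyl)-4,5-dimethyl-6-[(1S,6S,8R,8aR)-3,6,8-trimethyl-7-oxo-2-[2-(4,4,5,5-tetramethyl-1,3,2-dioxaborolan-2-yl)prop-1-en-1-yl]-1,5,6,7,8,8a-hexahydronaphthalen-1-yl]hexa-2,5-dienoic acid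
Conditions: LiOH·H2O (excess), THF/MeOH/H2O, rt, argon; then 1 M HCl to pH 4
Reagents that add atoms: lithium hydroxide, [Li+].[OH-]
Why: saponification of the methyl ester and, in the same pot, enolate-mediated epimerisation of C6 and C8 should converge on the all-equatorial (6S,8R) arrangement (C8 methyl trans to the C8a–C1 bond), while the alkenyl boronate masks the side-chain ketone so that no β,γ-enone meets base (partial loss of pinacol from boron is harmless).

Step 17
Reactants: 26 boronate acid (as in step 16)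
Product: 27 (2E,4S,5E)-4-(hydroxymethyl)-4,5-dimethyl-6-[(1S,6S,8R,8aR)-3,6,8-trimethyl-7-oxo-2-(2-oxopropyl)-1,5,6,7,8,8a-hexahydronaphthalen-1-yl]hexa-2,5-dienoic acid (target)
Conditions: H2O2 (30% aq.), pH 7.5 phosphate buffer, THF, 0 °C
Reagents that add atoms: hydrogen peroxide, OO
Why: oxidation of the alkenyl C–B bond (1,2-migration to oxygen) gives the trienol, which should ketonise by kinetic protonation at the carbon α to the new carbonyl, as dienols do in photodeconjugation, so the C2=C3–C4=C4a diene stays in ring A and the near-neutral buffer guards against later migration or epimerisation.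

**Compound list**

1 | 4-bromo-2,6-dimethylanisole | COc1c(C)cc(Br)cc1C | starting material
2 | (±)-propylene oxide | CC1CO1 | starting material
3 | (4-methoxy-3,5-dimethylphenyl)magnesium bromide | COc1c(C)cc([Mg]Br)cc1C | intermediate (not isolated)
4 | (±)-1-(4-methoxy-3,5-dimethylphenyl)propan-2-ol | COc1c(C)cc(CC(C)O)cc1C | intermediate
5 | 1-(4-methoxy-3,5-dimethylcyclohexa-1,4-dien-1-yl)propan-2-ol | COC1=C(C)CC(CC(C)O)=CC1C | intermediate
6 | 1-(6,10-dimethyl-1,4-dioxaspiro[4.5]dec-7-en-8-yl)propan-2-ol | CC(O)CC1=CC(C)C2(OCCO2)C(C)C1 | intermediate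
7 | 1-(6,10-dimethyl-1,4-dioxaspiro[4.5]dec-7-en-8-yl)propan-2-one | CC(=O)CC1=CC(C)C2(OCCO2)C(C)C1 | intermediate
8 | tert-butyl{[(1Z)-1-(6,10-dimethyl-1,4-dioxaspiro[4.5]dec-7-en-8-yl)prop-1-en-2-yl]oxy}dimethylsilane | C/C(O[Si](C)(C)C(C)(C)C)=C/C1=CC(C)C2(OCCO2)C(C)C1 | intermediate
9 | (2E)-3-methylpent-2-en-4-yn-1-ol | OC/C=C(C)/C#C | starting material
10 | dimethyl[(1E,3E)-5-(dimethylalumanyloxy)-2,3-dimethylpenta-1,3-dien-1-yl]alumane | C[Al](C)OC/C=C(C)/C(C)=C/[Al](C)C | intermediate (not isolated)
11 | (2E,4E)-5-iodo-3,4-dimethylpenta-2,4-dien-1-ol | OC/C=C(C)/C(C)=C/I | intermediate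
12 | [(2S,3S)-3-[(1E)-1-iodoprop-1-en-2-yl]-3-methyloxiran-2-yl]methanol | OC[C@@H]1O[C@@]1(C)/C(C)=C/I | intermediate
13 | tert-butyl{[(2S,3S)-3-[(1E)-1-iodoprop-1-en-2-yl]-3-methyloxiran-2-yl]methoxy}dimethylsilane | CC(C)(C)[Si](C)(C)OC[C@@H]1O[C@@]1(C)/C(C)=C/I | intermediate
14 | (2S,3E)-2-{[tert-butyl(dimethyl)silyl]oxymethyl}-4-iodo-2,3-dimethylbut-3-enal | O=C[C@](C)(CO[Si](C)(C)C(C)(C)C)/C(C)=C/I | intermediate
15 | methyl (2E,4S,5E)-4-{[tert-butyl(dimethyl)silyl]oxymethyl}-6-iodo-4,5-dimethylhexa-2,5-dienoate | COC(=O)/C=C/[C@](C)(CO[Si](C)(C)C(C)(C)C)/C(C)=C/I | intermediate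
16 | acrolein | C=CC=O | starting material
17 | methyl (2E,4S,5E,7E)-4-{[tert-butyl(dimethyl)silyl]oxymethyl}-4,5-dimethyl-9-oxonona-2,5,7-trienoate | O=C/C=C/C=C(\C)[C@](C)(/C=C/C(=O)OC)CO[Si](C)(C)C(C)(C)C | intermediate
18 | 3-(tert-butyldimethylsilyloxy)-2,3-dihydro form of 19 (β-silyloxy aldehyde, catalyst-bound in the flask; C2, C3, C6, C8 undefined) | O=CC1C(C)(O[Si](C)(C)C(C)(C)C)C=C2CC(C)C3(OCCO3)C(C)[C@H]2[C@@H]1/C=C(\C)[C@](C)(/C=C/C(=O)OC)CO[Si](C)(C)C(C)(C)C | intermediate (not isolated)
19 | methyl (2E,4S,5E)-4-{[tert-butyl(dimethyl)silyl]oxymethyl}-6-[(1S,8aR)-7,7-(ethylenedioxy)-2-formyl-3,6,8-trimethyl-1,5,6,7,8,8a-hexahydronaphthalen-1-yl]-4,5-dimethylhexa-2,5-dienoate (C6/C8 epimer mixture) | O=CC1=C(C)C=C2CC(C)C3(OCCO3)C(C)[C@H]2[C@@H]1/C=C(\C)[C@](C)(/C=C/C(=O)OC)CO[Si](C)(C)C(C)(C)C | intermediate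
20 | bis[(pinacolato)boryl]methane | CC1(C)OB(CB2OC(C)(C)C(C)(C)O2)OC1(C)C | starting material
21 | lithio-bis[(pinacolato)boryl]methane | [Li]C(B1OC(C)(C)C(C)(C)O1)B1OC(C)(C)C(C)(C)O1 | intermediate (not isolated)
22 | 1,1-bis[(pinacolato)boryl]ethane | CC(B1OC(C)(C)C(C)(C)O1)B1OC(C)(C)C(C)(C)O1 | intermediate
23 | 1-lithio-1,1-bis[(pinacolato)boryl]ethane | [Li]C(C)(B1OC(C)(C)C(C)(C)O1)B1OC(C)(C)C(C)(C)O1 | intermediate (not isolated)
24 | methyl (2E,4S,5E)-4-{[tert-butyl(dimethyl)silyl]oxymethyl}-6-[(1S,8aR)-7,7-(ethylenedioxy)-3,6,8-trimethyl-2-[2-(pinacolboryl)prop-1-en-1-yl]-1,5,6,7,8,8a-hexahydronaphthalen-1-yl]-4,5-dimethylhexa-2,5-dienoate | CC(=CC1=C(C)C=C2CC(C)C3(OCCO3)C(C)[C@H]2[C@@H]1/C=C(\C)[C@](C)(/C=C/C(=O)OC)CO[Si](C)(C)C(C)(C)C)B1OC(C)(C)C(C)(C)O1 | intermediate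
25 | methyl (2E,4S,5E)-4-(hydroxymethyl)-4,5-dimethyl-6-[(1S,8aR)-3,6,8-trimethyl-7-oxo-2-[2-(pinacolboryl)prop-1-en-1-yl]-1,5,6,7,8,8a-hexahydronaphthalen-1-yl]hexa-2,5-dienoate | CC(=CC1=C(C)C=C2CC(C)C(=O)C(C)[C@H]2[C@@H]1/C=C(\C)[C@](C)(/C=C/C(=O)OC)CO)B1OC(C)(C)C(C)(C)O1 | intermediate
26 | (2E,4S,5E)-4-(hydroxymethyl)-4,5-dimethyl-6-[(1S,6S,8R,8aR)-3,6,8-trimethyl-7-oxo-2-[2-(pinacolboryl)prop-1-en-1-yl]-1,5,6,7,8,8a-hexahydronaphthalen-1-yl]hexa-2,5-dienoic acid | CC(=CC1=C(C)C=C2C[C@H](C)C(=O)[C@H](C)[C@H]2[C@@H]1/C=C(\C)[C@](C)(/C=C/C(=O)O)CO)B1OC(C)(C)C(C)(C)O1 | intermediate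
27 | (2E,4S,5E)-4-(hydroxymethyl)-4,5-dimethyl-6-[(1S,6S,8R,8aR)-3,6,8-trimethyl-7-oxo-2-(2-oxopropyl)-1,5,6,7,8,8a-hexahydronaphthalen-1-yl]hexa-2,5-dienoic acid | CC(=O)CC1=C(C)C=C2C[C@H](C)C(=O)[C@H](C)[C@H]2[C@@H]1/C=C(\C)[C@](C)(/C=C/C(=O)O)CO | target

**Totals**

Total step count: 17. Longest linear sequence: 11 steps (steps 6–12, then 14–17).

**Steps most likely to fail, with fallbacks**

Step 12 (proposed new method). What may go wrong: the Michael adduct may not cyclise, because the enone can form with its acetyl group turned away from C8a and aldol addition to a ketone is slow; the dienol ether may attack through its α-carbon; and the mismatched enantiomer of 8 may erode facial selectivity at C8a. The fallback uses known chemistry and splits the domino into two separately run reactions, setting out from 8 and 17 and returning at 19. First, the diarylprolinol-silyl-ether-catalysed vinylogous Mukaiyama–Michael addition is run at −40 °C in wet CH2Cl2 with stoichiometric acid and stopped at the open-chain stage, giving the keto-aldehyde F1 after loss of the silyl group. Second, F1 is cyclodehydrated with piperidinium acetate (toluene, 60 °C), the classical amine-salt aldol condensation of 7-oxo-aldehydes to 2-methylcyclohex-1-enecarbaldehydes; the enone geometry can equilibrate under these conditions by reversible amine conjugate addition. This gives 19.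

Step 17. What may go wrong: ketonisation of the trienol by protonation at the vinylogous positions (C3 or C4a), or later base-mediated migration of the β,γ-double bond into conjugation with the new ketone. The fallback avoids any dienol by making the ketone through Wacker oxidation; it sets out from 19 and returns at 27. Luche reduction (NaBH4, CeCl3·7H2O, MeOH, −40 °C) gives the allylic alcohol F3. Acylation (ClCO2Me, pyridine) gives the methyl carbonate F4. Stille coupling with tributyl(vinyl)stannane [Pd2(dba)3, tri(2-furyl)phosphine, DMF, 40 °C], expected at the primary allyl terminus, gives the 2-allyl compound F5. Acid hydrolysis as in step 15 gives the keto alcohol F6, and LiOH as in step 16 gives the equilibrated acid F7; the allyl group tolerates both. Tsuji–Wacker oxidation of the terminal alkene (PdCl2, CuCl, O2, DMF/H2O) then gives 27.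

Step 14. What may go wrong: slow addition of the bulky α-boryl carbanion to the hindered tetrasubstituted enal, with competing deprotonation at the vinylogously acidic C8a–H. The fallback sets out from 19 and returns at 24. Stork–Zhao-type Wittig olefination with (1-iodoethylidene)triphenylphosphorane (from ethyltriphenylphosphonium bromide, n-BuLi, I2, then NaN(SiMe3)2, THF, −78 °C) gives the alkenyl iodide F2. Miyaura borylation [bis(pinacolato)diboron, PdCl2(dppf), KOAc, dioxane, 50 °C] then gives 24.

Further compounds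
F1 | step 12 | methyl (2E,4S,5E)-4-{[tert-butyl(dimethyl)silyl]oxymethyl}-4,5-dimethyl-6-[(1S)-1-[(6R)-1,5-dimethyl-3-(2-oxopropylidene)-... ring B ketal]-3-oxopropyl] hexa-2,5-dienoate, i.e. the open-chain Michael adduct (7-oxo-aldehyde; enone geometry and C6/C8 undefined) | CC(=O)C=C1CC(C)C2(OCCO2)C(C)[C@H]1[C@@H](CC=O)/C=C(\C)[C@](C)(/C=C/C(=O)OC)CO[Si](C)(C)C(C)(C)C
F2 | step 14 | 2-(2-iodoprop-1-en-1-yl) analogue of 19 (alkenyl iodide in place of the formyl group) | CC(I)=CC1=C(C)C=C2CC(C)C3(OCCO3)C(C)[C@H]2[C@@H]1/C=C(\C)[C@](C)(/C=C/C(=O)OC)CO[Si](C)(C)C(C)(C)C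
F3 | step 17 | 2-(hydroxymethyl) analogue of 19 (allylic alcohol) | OCC1=C(C)C=C2CC(C)C3(OCCO3)C(C)[C@H]2[C@@H]1/C=C(\C)[C@](C)(/C=C/C(=O)OC)CO[Si](C)(C)C(C)(C)C
F4 | step 17 | methyl carbonate of F3 | COC(=O)OCC1=C(C)C=C2CC(C)C3(OCCO3)C(C)[C@H]2[C@@H]1/C=C(\C)[C@](C)(/C=C/C(=O)OC)CO[Si](C)(C)C(C)(C)C
F5 | step 17 | 2-allyl analogue of 19 | C=CCC1=C(C)C=C2CC(C)C3(OCCO3)C(C)[C@H]2[C@@H]1/C=C(\C)[C@](C)(/C=C/C(=O)OC)CO[Si](C)(C)C(C)(C)C
F6 | step 17 | 2-allyl keto alcohol methyl ester (ketal and silyl ether removed; C6/C8 undefined) | C=CCC1=C(C)C=C2CC(C)C(=O)C(C)[C@H]2[C@@H]1/C=C(\C)[C@](C)(/C=C/C(=O)OC)CO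
F7 | step 17 | (6S,8R)-2-allyl keto alcohol acid | C=CCC1=C(C)C=C2C[C@H](C)C(=O)[C@H](C)[C@H]2[C@@H]1/C=C(\C)[C@](C)(/C=C/C(=O)O)CO
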